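**Retrosynthetic overview**

1. The strategy rests on ring D: its ether oxygen joins the ring C fusion CH–O carbon to a gem-dimethyl carbon that lies next to the ring D C=O carbon. That O–C(CH3)2 carbon is the Markovnikov carbon of an isopropenyl ketal, so ring D is opened at this O–C bond (hydrogen-atom-transfer hydroalkoxylation, 7-exo).
2. Rings A/B and C/D carry the same three stereocentres (methyl-bearing fusion carbon, CH–O carbon, CH that holds the linker), so one bicyclic α-methylene ketone 22 is made once and feeds both halves.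
3. The last C–C bond is the central CH2–CH2 linker, made by conjugate addition of a ring A/B alkylcopper (from a phenyl thioether) to 22. MeMgBr/CeCl3 then builds the ring C carbinol, and acid frees the ring D ketone and the ring B alcohol.
4. The cyclisation precursor comes from an anti-selective copper-catalysed addition of a ketal-bearing Grignard reagent to (S)-3-methyl-4-silyloxycyclohexenone (Shi epoxidation sets the absolute configuration), then enolate hydroxymethylation.
5. Ring order: ring C (from the cyclohexenone), then ring D (key step); the same bicycle is then re-tailored into rings A/B (methylenation, ketal removal, CBS reduction) before the union.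

Key step: step 14

Remark: bicyclic compounds are numbered on the 1-benzoxepine frame (O1; C2 gem-dimethyl carbon; C3 oxepane carbonyl, ketal or carbinol carbon; C5a methyl-bearing fusion carbon; C6 CH that carries the linker; C7 C=O, C(OH)CH3 or C=CH2 of the carbocycle; C9a CH–O). Compounds 18–21 are assumed to be carried as mixtures of epimers at the carbon bearing the CH2O group, a centre that step 15 erases and that steps 16 and 21 set again by protonation. A pivalate replaces a silyl ether on that CH2O group because it later serves as the leaving group.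

**Route**

Step 1
Reactants: 1 3-methylcyclohex-2-en-1-one
Product: 2 7-methyl-1,4-dioxaspiro[4.5]dec-7-ene
Conditions: HOCH2CH2OH, p-toluenesulfonic acid monohydrate (cat.), benzene, reflux, azeotropic removal of water
Reagents that add atoms: ethylene glycol, OCCO
Why: Acid-catalysed ketalisation of a cyclohexenone passes through the dienol ether, so the double bond should leave conjugation and settle in the trisubstituted β,γ-position (ketalisation with deconjugation), which places the alkene where the ring oxygen is needed.

Step 2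
Reactants: 2 7-methyl-1,4-dioxaspiro[4.5]dec-7-ene
Product: 3 (1R,6S)-1-methyl-7-oxabicyclo[4.1.0]heptan-3-one ethylene ketal
Conditions: 1,2:4,5-di-O-isopropylidene-β-L-erythro-2,3-hexodiulo-2,6-pyranose (0.3 equiv), KHSO5 (as 2KHSO5·KHSO4·K2SO4), K2CO3, Bu4NHSO4 (cat.), MeCN/CH2(OMe)2/aq. Na2B4O7 buffer, 0 °C
Reagents that add atoms: potassium peroxymonosulfate, [K+].[O-]S(=O)(=O)OO
Why: Shi epoxidation of the trisubstituted alkene through the spiro dioxirane transition state should deliver oxygen to the face that makes the secondary epoxide carbon (S) when the L-sugar-derived ketone is used, and the basic buffer leaves the ketal intact.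

Step 3
Reactants: 3 (1R,6S)-1-methyl-7-oxabicyclo[4.1.0]heptan-3-one ethylene ketal
Product: 5 (S)-4-hydroxy-3-methylcyclohex-2-en-1-one, via epoxy ketone 4 (not isolated)
Conditions: 0.5 M aq. H2SO4, THF, 0 °C → rt; then Et3N, 0 °C
Reagents that add atoms: water, O
Why: Hydrolysis of the ketal gives a β,γ-epoxy ketone whose enol or enolate opens the epoxide at the tertiary carbon (E1cB-type β-elimination) to the conjugated γ-hydroxy enone, and because the C–O bond at the secondary carbon is never broken the (S) configuration from step 2 is carried into the carbinol.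

Step 4
Reactants: 5 (S)-4-hydroxy-3-methylcyclohex-2-en-1-one
Product: 6 (S)-3-methyl-4-(triethylsilyloxy)cyclohex-2-en-1-one
Conditions: Et3SiCl, imidazole, DMF, 0 °C
Reagents that add atoms: chlorotriethylsilane, CC[Si](Cl)(CC)CC
Why: Imidazole-mediated silylation protects the allylic alcohol as a silyl ether, the γ-substituent known to direct cuprate additions to the opposite face and to survive them without elimination.

Step 5
Reactants: 7 methyl 3-hydroxypropanoate
Product: 8 methyl 3-(tert-butyldimethylsilyloxy)propanoate
Conditions: t-BuMe2SiCl, imidazole, CH2Cl2, rt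
Reagents that add atoms: tert-butylchlorodimethylsilane, CC(C)(C)[Si](C)(C)Cl
Why: Standard silylation masks the primary alcohol so that the ester can be treated with organomagnesium reagents.

Step 6
Reactants: 8 methyl 3-(tert-butyldimethylsilyloxy)propanoate; 9 isopropenylmagnesium bromide
Product: 11 1-(tert-butyldimethylsilyloxy)-4-methylpent-4-en-3-one, via Weinreb amide 10 (not isolated)
Conditions: MeNH(OMe)·HCl, i-PrMgCl, THF, −20 °C; then 9, −20 → 0 °C; cold aq. NH4Cl
Reagents that add atoms: none
Why: Telescoped Weinreb ketone synthesis, in which the magnesium amide converts the ester into the N-methoxy-N-methylamide and the chelated tetrahedral adduct of the alkenyl Grignard reagent collapses to the enone only on work-up, so no tertiary alcohol forms.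

Step 7
Reactants: 11 1-(tert-butyldimethylsilyloxy)-4-methylpent-4-en-3-one
Product: 12 tert-butyldimethyl{2-[2-(prop-1-en-2-yl)-1,3-dioxolan-2-yl]ethoxy}silane
Conditions: (Me3SiOCH2)2, Me3SiOTf (cat.), CH2Cl2, −78 → −20 °C; pyridine quench
Reagents that add atoms: 1,2-bis(trimethylsilyloxy)ethane, C[Si](C)(C)OCCO[Si](C)(C)C
Why: Noyori ketalisation under aprotic low-temperature conditions converts the enone into its dioxolane without conjugate addition, and the isopropenyl double bond has no position to migrate to.

Step 8
Reactants: 12 tert-butyldimethyl{2-[2-(prop-1-en-2-yl)-1,3-dioxolan-2-yl]ethoxy}silane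
Product: 13 2-[2-(prop-1-en-2-yl)-1,3-dioxolan-2-yl]ethan-1-ol
Conditions: Bu4NF, THF, 0 °C
Reagents that add atoms: none
Why: Fluoride-induced desilylation frees the primary alcohol under basic conditions that the acid-labile allylic ketal tolerates.

Step 9
Reactants: 13 2-[2-(prop-1-en-2-yl)-1,3-dioxolan-2-yl]ethan-1-ol
Product: 14 2-(2-bromoethyl)-2-(prop-1-en-2-yl)-1,3-dioxolane
Conditions: CBr4, PPh3, 2,6-lutidine, CH2Cl2, 0 °C
Reagents that add atoms: tetrabromomethane, BrC(Br)(Br)Br
Why: The Appel reaction turns the primary alcohol into the bromide under buffered, essentially neutral conditions that preserve the ketal.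

Step 10
Reactants: 14 2-(2-bromoethyl)-2-(prop-1-en-2-yl)-1,3-dioxolane; 6 (S)-3-methyl-4-(triethylsilyloxy)cyclohex-2-en-1-one
Product: 16 (3S,4S)-3-methyl-3-{2-[2-(prop-1-en-2-yl)-1,3-dioxolan-2-yl]ethyl}-4-(triethylsilyloxy)-1-(trimethylsilyloxy)cyclohex-1-ene, via Grignard reagent 15 (not isolated)
Conditions: Mg, THF, 20 °C; then CuBr·SMe2 (10 mol%), Me3SiCl, hexamethylphosphoric triamide, 6, THF, −78 °C; Et3N quench
Reagents that add atoms: chlorotrimethylsilane, C[Si](C)(C)Cl
Why: Copper-catalysed conjugate addition of the γ-ketal Grignard reagent, accelerated by the chlorosilane, should occur anti to the pseudo-axial γ-silyloxy group, which sets the quaternary carbon (S) with the new chain trans to oxygen and traps the regiodefined enolate as its silyl ether.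

Step 11
Reactants: 16 (3S,4S)-3-methyl-3-{2-[2-(prop-1-en-2-yl)-1,3-dioxolan-2-yl]ethyl}-4-(triethylsilyloxy)-1-(trimethylsilyloxy)cyclohex-1-ene
Product: 18 (3S,4S)-2-(hydroxymethyl)-3-methyl-3-{2-[2-(prop-1-en-2-yl)-1,3-dioxolan-2-yl]ethyl}-4-(triethylsilyloxy)cyclohexan-1-one (C2 epimers), via lithium enolate 17 (not isolated)
Conditions: MeLi, THF, 0 °C; then CH2O (gas from cracked paraformaldehyde), −78 °C; aq. NH4Cl
Reagents that add atoms: formaldehyde, C=O
Why: Methyllithium cleaves the O–Si bond to the lithium enolate without loss of regiochemistry and the aldol reaction with monomeric formaldehyde installs the one-carbon unit next to the quaternary centre; both C2 epimers are acceptable because this centre is erased in step 15.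

Step 12
Reactants: 18 (3S,4S)-2-(hydroxymethyl)-3-methyl-3-{2-[2-(prop-1-en-2-yl)-1,3-dioxolan-2-yl]ethyl}-4-(triethylsilyloxy)cyclohexan-1-one (C2 epimers)
Product: 19 [(2S,3S)-2-methyl-6-oxo-2-{2-[2-(prop-1-en-2-yl)-1,3-dioxolan-2-yl]ethyl}-3-(triethylsilyloxy)cyclohexyl]methyl pivalate (C1 epimers)
Conditions: t-BuCOCl, pyridine, 4-(dimethylamino)pyridine (cat.), CH2Cl2, 0 °C
Reagents that add atoms: pivaloyl chloride, CC(C)(C)C(=O)Cl
Why: Acylation of the only free hydroxyl gives a pivalate that is inert to fluoride and to the cobalt hydride chemistry and later serves as the leaving group for enone formation.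

Step 13
Reactants: 19 [(2S,3S)-2-methyl-6-oxo-2-{2-[2-(prop-1-en-2-yl)-1,3-dioxolan-2-yl]ethyl}-3-(triethylsilyloxy)cyclohexyl]methyl pivalate (C1 epimers)
Product: 20 [(2S,3S)-3-hydroxy-2-methyl-6-oxo-2-{2-[2-(prop-1-en-2-yl)-1,3-dioxolan-2-yl]ethyl}cyclohexyl]methyl pivalate (C1 epimers)
Conditions: HF·pyridine, pyridine, THF, 0 °C → rt
Reagents that add atoms: none
Why: Buffered HF·pyridine removes the triethylsilyl ether (acid-type desilylation) under anhydrous conditions that spare the pivalate and the allylic ketal and expose the ring hydroxyl for the cyclisation.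

Step 14
Reactants: 20 [(2S,3S)-3-hydroxy-2-methyl-6-oxo-2-{2-[2-(prop-1-en-2-yl)-1,3-dioxolan-2-yl]ethyl}cyclohexyl]methyl pivalate (C1 epimers)
Product: 21 [(5aS,9aS)-2,2,5a-trimethyl-3,7-dioxoperhydro-1-benzoxepin-6-yl]methyl pivalate 3-ethylene ketal (C6 epimers)
Conditions: Co(salen) [N,N′-bis(salicylidene)ethylenediaminatocobalt, divalent cobalt] (5 mol%), N-fluoro-2,4,6-trimethylpyridinium triflate (1.5 equiv), PhSiH3 (1.5 equiv), PhCF3, 0 °C → rt, argon
Reagents that add atoms: none
Why: Proposed new method: the silane and the N-fluoropyridinium oxidant convert the cobalt–salen complex into a cobalt hydride that transfers a hydrogen atom to the terminal CH2 of the only alkene, and the tertiary radical is captured and oxidised to a high-valent alkylcobalt species (a cation equivalent) that the ring hydroxyl displaces, the proton going to the liberated 2,4,6-trimethylpyridine. The closest known reaction is the cobalt–salen, silane and N-fluoropyridinium Markovnikov hydroalkoxylation of unactivated alkenes (a Mukaiyama-type radical-polar crossover), which is established for five- and six-membered cyclic ethers but not for an oxepane or for a carbon flanked by a ketal. Ring D closes in a 7-exo mode, and because oxygen can only bond to the Markovnikov carbon, the six-membered ether that competes in hydroxy-epoxide openings cannot arise. No stereocentre is created, since the new ether carbon carries two methyl groups, so the step needs only chemo- and regioselectivity. These are secured by the single alkene, by the equatorial hydroxyl and equatorial side chain that sit gauche on the chair of ring C, by the quaternary carbon and the ketal carbon that fold the tether, and by the fact that reverse hydrogen-atom transfer can only regenerate the same isopropenyl group, while ketone, pivalate and ketal are inert to the cobalt hydride. The hazards are the inductive brake of the ketal on the cation-like stage, which favours plain reduction of the alkene, and a 1,2-alkyl shift toward a dioxolanylium ion, both countered by the non-coordinating solvent and the high effective molarity of the hydroxyl.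

Step 15
Reactants: 21 [(5aS,9aS)-2,2,5a-trimethyl-3,7-dioxoperhydro-1-benzoxepin-6-yl]methyl pivalate 3-ethylene ketal (C6 epimers)
Product: 22 (5aS,9aS)-2,2,5a-trimethyl-6-methylideneperhydro-1-benzoxepine-3,7-dione 3-ethylene ketal
Conditions: 1,8-diazabicyclo[5.4.0]undec-7-ene, toluene, rt → 50 °C
Reagents that add atoms: none
Why: The β-acyloxy ketone undergoes E1cB elimination of pivalate under the amidine base, and both C6 epimers converge on one α-methylene ketone that is the common precursor of the two halves.

Step 16
Reactants: 22 (5aS,9aS)-2,2,5a-trimethyl-6-methylideneperhydro-1-benzoxepine-3,7-dione 3-ethylene ketal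
Product: 23 (5aS,6S,9aS)-2,2,5a-trimethyl-6-[(phenylsulfanyl)methyl]perhydro-1-benzoxepine-3,7-dione 3-ethylene ketal
Conditions: PhSH, Et3N (cat.), CH2Cl2, −20 °C
Reagents that add atoms: thiophenol, Sc1ccccc1
Why: Thia-Michael addition to the unhindered exocyclic terminus is followed by protonation at C6 from the face opposite the axial C5a methyl group (axial protonation), which places the CH2SPh group equatorial, the arrangement that is also thermodynamically preferred.

Step 17
Reactants: 23 (5aS,6S,9aS)-2,2,5a-trimethyl-6-[(phenylsulfanyl)methyl]perhydro-1-benzoxepine-3,7-dione 3-ethylene ketal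
Product: 24 (5aS,6R,9aS)-2,2,5a-trimethyl-7-methylidene-6-[(phenylsulfanyl)methyl]perhydro-1-benzoxepin-3-one ethylene ketal
Conditions: Zn, CH2Br2, TiCl4, THF (reagent pre-formed, 0 °C); then 23, CH2Cl2, 0 °C → rt
Reagents that add atoms: dibromomethane, BrCBr
Why: Lombardo methylenation with the non-basic CH2Br2–Zn–TiCl4 reagent converts the hindered, epimerisable ketone into the exocyclic alkene without enolisation or β-elimination of thiolate, so C6 keeps its configuration (the descriptor changes only through the priority rules).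

Step 18
Reactants: 24 (5aS,6R,9aS)-2,2,5a-trimethyl-7-methylidene-6-[(phenylsulfanyl)methyl]perhydro-1-benzoxepin-3-one ethylene ketal
Product: 25 (5aS,6R,9aS)-2,2,5a-trimethyl-7-methylidene-6-[(phenylsulfanyl)methyl]perhydro-1-benzoxepin-3-one
Conditions: p-toluenesulfonic acid monohydrate (cat.), acetone/H2O, rt
Reagents that add atoms: water, O
Why: Acid-catalysed transketalisation to acetone and water frees the oxepanone at room temperature, conditions under which the 1,1-disubstituted alkene and the thioether should survive.

Step 19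
Reactants: 25 (5aS,6R,9aS)-2,2,5a-trimethyl-7-methylidene-6-[(phenylsulfanyl)methyl]perhydro-1-benzoxepin-3-one
Product: 26 (3S,5aS,6R,9aS)-2,2,5a-trimethyl-7-methylidene-6-[(phenylsulfanyl)methyl]perhydro-1-benzoxepin-3-ol
Conditions: (R)-1-methyl-3,3-diphenyl-tetrahydro-1H,3H-pyrrolo[1,2-c][1,3,2]oxazaborole (1.0 equiv), catecholborane, toluene, −78 → −30 °C; then MeOH, aq. NaOH
Reagents that add atoms: none
Why: Corey–Bakshi–Shibata reduction in which the ketone binds the oxazaborolidine with the fully substituted C2 as the large group and the C4 methylene as the small one, so the (R)-catalyst should deliver hydride to the face that gives the (3S)-alcohol, while catecholborane leaves the exocyclic alkene untouched.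

Step 20
Reactants: 26 (3S,5aS,6R,9aS)-2,2,5a-trimethyl-7-methylidene-6-[(phenylsulfanyl)methyl]perhydro-1-benzoxepin-3-ol
Product: 27 (3S,5aS,6R,9aS)-2,2,5a-trimethyl-7-methylidene-6-[(phenylsulfanyl)methyl]-3-(triethylsilyloxy)perhydro-1-benzoxepine
Conditions: Et3SiOTf, 2,6-lutidine, CH2Cl2, −78 °C
Reagents that add atoms: triethylsilyl trifluoromethanesulfonate, CC[Si](CC)(CC)OS(=O)(=O)C(F)(F)F
Why: Silylation of the hindered secondary alcohol with the silyl triflate protects it against the organolithium of the next step as an ether that falls off in the final acid step.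

Step 21
Reactants: 27 (3S,5aS,6R,9aS)-2,2,5a-trimethyl-7-methylidene-6-[(phenylsulfanyl)methyl]-3-(triethylsilyloxy)perhydro-1-benzoxepine; 22 (5aS,9aS)-2,2,5a-trimethyl-6-methylideneperhydro-1-benzoxepine-3,7-dione 3-ethylene ketal
Product: 31 linked ketone in which C6 of the ring A/B silyl ether is joined through CH2CH2 to C6 of the ring C/D 7-ketone 3-ethylene ketal, via alkyllithium 28 (not isolated), via thiolato cuprate 29 (not isolated), via silyl enol ether 30 (not isolated)
Conditions: lithium 4,4′-di-tert-butylbiphenylide (2.1 equiv), THF, −78 °C; CuBr·SMe2 (1 equiv), −78 → −50 °C; Me3SiCl, then 22, −78 → −40 °C; K2CO3, MeOH, 0 °C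
Reagents that add atoms: none
Why: Reductive lithiation of the phenyl thioether gives the primary alkyllithium and lithium thiophenolate, which with CuBr form a mixed thiolato cuprate that transfers only the alkyl group in a chlorosilane-accelerated conjugate addition to the exocyclic enone, and protonation of the released enolate from the face opposite the axial C5a methyl group sets C6 of ring C with the linker equatorial (S).

Step 22
Reactants: 31 linked ketone
Product: 32 linked tertiary alcohol, the (7R)-7-hydroxy-7-methyl compound that still carries the ring D ketal and the ring B silyl ether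
Conditions: MeMgBr, CeCl3, THF, −78 °C; aq. NH4Cl
Reagents that add atoms: methylmagnesium bromide, C[Mg]Br
Why: The organocerium reagent adds to the hindered ketone without enolisation, and because the axial C5a methyl group blocks the axial trajectory the methyl group enters equatorially and the hydroxyl ends up axial, which is the (7R) configuration of the target.

Step 23
Reactants: 32 linked tertiary alcohol
Product: 33 CNP0160418.1
Conditions: p-toluenesulfonic acid monohydrate (cat.), acetone/H2O, rt
Reagents that add atoms: water, O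
Why: Acid-catalysed transketalisation releases the ring D ketone and the same medium hydrolyses the triethylsilyl ether, while dilute acid at room temperature should leave the exocyclic alkene and the tertiary alcohol untouched.

**Compound list**

1 | 3-methylcyclohex-2-en-1-one | CC1=CC(=O)CCC1 | starting material
2 | 7-methyl-1,4-dioxaspiro[4.5]dec-7-ene | CC1=CCCC2(C1)OCCO2 | intermediate
3 | (1R,6S)-1-methyl-7-oxabicyclo[4.1.0]heptan-3-one ethylene ketal | C[C@@]12CC3(OCCO3)CC[C@@H]1O2 | intermediate
4 | (1R,6S)-1-methyl-7-oxabicyclo[4.1.0]heptan-3-one (formed in the flask) | C[C@@]12CC(=O)CC[C@@H]1O2 | intermediate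
5 | (S)-4-hydroxy-3-methylcyclohex-2-en-1-one | O=C1CC[C@H](O)C(C)=C1 | intermediate
6 | (S)-3-methyl-4-(triethylsilyloxy)cyclohex-2-en-1-one | O=C1CC[C@H](O[Si](CC)(CC)CC)C(C)=C1 | intermediate
7 | methyl 3-hydroxypropanoate | COC(=O)CCO | starting material
8 | methyl 3-(tert-butyldimethylsilyloxy)propanoate | COC(=O)CCO[Si](C)(C)C(C)(C)C | intermediate
9 | isopropenylmagnesium bromide | CC(=C)[Mg]Br | starting material
10 | 3-(tert-butyldimethylsilyloxy)-N-methoxy-N-methylpropanamide (formed in the flask) | CON(C)C(=O)CCO[Si](C)(C)C(C)(C)C | intermediate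
11 | 1-(tert-butyldimethylsilyloxy)-4-methylpent-4-en-3-one | CC(=C)C(=O)CCO[Si](C)(C)C(C)(C)C | intermediate
12 | tert-butyldimethyl{2-[2-(prop-1-en-2-yl)-1,3-dioxolan-2-yl]ethoxy}silane | CC(=C)C1(CCO[Si](C)(C)C(C)(C)C)OCCO1 | intermediate
13 | 2-[2-(prop-1-en-2-yl)-1,3-dioxolan-2-yl]ethan-1-ol | CC(=C)C1(CCO)OCCO1 | intermediate
14 | 2-(2-bromoethyl)-2-(prop-1-en-2-yl)-1,3-dioxolane | CC(=C)C1(CCBr)OCCO1 | intermediate
15 | {2-[2-(prop-1-en-2-yl)-1,3-dioxolan-2-yl]ethyl}magnesium bromide (formed in the flask) | CC(=C)C1(CC[Mg]Br)OCCO1 | intermediate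
16 | (3S,4S)-3-methyl-3-{2-[2-(prop-1-en-2-yl)-1,3-dioxolan-2-yl]ethyl}-4-(triethylsilyloxy)-1-(trimethylsilyloxy)cyclohex-1-ene | C[Si](C)(C)OC1=C[C@](C)(CCC2(OCCO2)C(C)=C)[C@@H](O[Si](CC)(CC)CC)CC1 | intermediate
17 | lithium enolate of the (3S,4S)-cyclohexanone (formed in the flask) | [Li]OC1=C[C@](C)(CCC2(OCCO2)C(C)=C)[C@@H](O[Si](CC)(CC)CC)CC1 | intermediate
18 | (3S,4S)-2-(hydroxymethyl)-3-methyl-3-{2-[2-(prop-1-en-2-yl)-1,3-dioxolan-2-yl]ethyl}-4-(triethylsilyloxy)cyclohexan-1-one, C2 epimers | O=C1CC[C@H](O[Si](CC)(CC)CC)[C@@](C)(CCC2(OCCO2)C(C)=C)C1CO | intermediate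
19 | [(2S,3S)-2-methyl-6-oxo-2-{2-[2-(prop-1-en-2-yl)-1,3-dioxolan-2-yl]ethyl}-3-(triethylsilyloxy)cyclohexyl]methyl pivalate, C1 epimers | O=C1CC[C@H](O[Si](CC)(CC)CC)[C@@](C)(CCC2(OCCO2)C(C)=C)C1COC(=O)C(C)(C)C | intermediate
20 | [(2S,3S)-3-hydroxy-2-methyl-6-oxo-2-{2-[2-(prop-1-en-2-yl)-1,3-dioxolan-2-yl]ethyl}cyclohexyl]methyl pivalate, C1 epimers (cyclisation precursor) | O=C1CC[C@H](O)[C@@](C)(CCC2(OCCO2)C(C)=C)C1COC(=O)C(C)(C)C | intermediate
21 | [(5aS,9aS)-2,2,5a-trimethyl-3,7-dioxoperhydro-1-benzoxepin-6-yl]methyl pivalate 3-ethylene ketal, C6 epimers (ring C/D bicycle) | O=C1CC[C@@H]2OC(C)(C)C3(OCCO3)CC[C@@]2(C)C1COC(=O)C(C)(C)C | intermediate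
22 | (5aS,9aS)-2,2,5a-trimethyl-6-methylideneperhydro-1-benzoxepine-3,7-dione 3-ethylene ketal | C=C1C(=O)CC[C@@H]2OC(C)(C)C3(OCCO3)CC[C@@]12C | intermediate
23 | (5aS,6S,9aS)-2,2,5a-trimethyl-6-[(phenylsulfanyl)methyl]perhydro-1-benzoxepine-3,7-dione 3-ethylene ketal | O=C1CC[C@@H]2OC(C)(C)C3(OCCO3)CC[C@@]2(C)[C@@H]1CSc1ccccc1 | intermediate
24 | (5aS,6R,9aS)-2,2,5a-trimethyl-7-methylidene-6-[(phenylsulfanyl)methyl]perhydro-1-benzoxepin-3-one ethylene ketal | C=C1CC[C@@H]2OC(C)(C)C3(OCCO3)CC[C@@]2(C)[C@@H]1CSc1ccccc1 | intermediate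
25 | (5aS,6R,9aS)-2,2,5a-trimethyl-7-methylidene-6-[(phenylsulfanyl)methyl]perhydro-1-benzoxepin-3-one | C=C1CC[C@@H]2OC(C)(C)C(=O)CC[C@@]2(C)[C@@H]1CSc1ccccc1 | intermediate
26 | (3S,5aS,6R,9aS)-2,2,5a-trimethyl-7-methylidene-6-[(phenylsulfanyl)methyl]perhydro-1-benzoxepin-3-ol | C=C1CC[C@@H]2OC(C)(C)[C@@H](O)CC[C@@]2(C)[C@@H]1CSc1ccccc1 | intermediate
27 | (3S,5aS,6R,9aS)-2,2,5a-trimethyl-7-methylidene-6-[(phenylsulfanyl)methyl]-3-(triethylsilyloxy)perhydro-1-benzoxepine | C=C1CC[C@@H]2OC(C)(C)[C@@H](O[Si](CC)(CC)CC)CC[C@@]2(C)[C@@H]1CSc1ccccc1 | intermediate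
28 | ring A/B (C6-methyl)lithium reagent (formed in the flask) | C=C1CC[C@@H]2OC(C)(C)[C@@H](O[Si](CC)(CC)CC)CC[C@@]2(C)[C@@H]1C[Li] | intermediate
29 | lithium alkyl(phenylthiolato)cuprate of the ring A/B fragment (formed in the flask) | [Li+].C=C1CC[C@@H]2OC(C)(C)[C@@H](O[Si](CC)(CC)CC)CC[C@@]2(C)[C@@H]1C[Cu-]Sc1ccccc1 | intermediate
30 | trimethylsilyl enol ether of the linked ketone (formed in the flask) | C=C1CC[C@@H]2OC(C)(C)[C@@H](O[Si](CC)(CC)CC)CC[C@@]2(C)[C@@H]1CCC1=C(O[Si](C)(C)C)CC[C@@H]2OC(C)(C)C3(OCCO3)CC[C@@]12C | intermediate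
31 | linked ketone: ring A/B half (3S,5aS,6R,9aS) with 3-triethylsilyloxy and 7-methylidene, joined C6–CH2CH2–C6 to the ring C/D half (5aS,6S,9aS) with 7-ketone and 3-ethylene ketal | C=C1CC[C@@H]2OC(C)(C)[C@@H](O[Si](CC)(CC)CC)CC[C@@]2(C)[C@@H]1CC[C@H]1[C@]2(C)CCC3(OCCO3)C(C)(C)O[C@H]2CCC1=O | intermediate
32 | linked tertiary alcohol: as 31 with (7R)-7-hydroxy-7-methyl in ring C (axial hydroxyl) | C=C1CC[C@@H]2OC(C)(C)[C@@H](O[Si](CC)(CC)CC)CC[C@@]2(C)[C@@H]1CC[C@H]1[C@]2(C)CCC3(OCCO3)C(C)(C)O[C@H]2CC[C@@]1(C)O | intermediate
33 | CNP0160418.1: ring A/B half (3S,5aS,6R,9aS)-3-hydroxy-7-methylidene, ring C/D half (5aS,6S,7R,9aS)-7-hydroxy-7-methyl-3-oxo | C=C1CC[C@@H]2OC(C)(C)[C@@H](O)CC[C@@]2(C)[C@@H]1CC[C@H]1[C@]2(C)CCC(=O)C(C)(C)O[C@H]2CC[C@@]1(C)O | target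

**Step count and risks**

Total step count: 23. Longest linear sequence: 19 steps (steps 5–9, then 10–23, from methyl 3-hydroxypropanoate).

Steps most likely to fail:

Step 14. The electron-withdrawing ketal next to the tertiary radical may slow its oxidation, so that the alkene is merely reduced. If a free cation does form, an alkyl group may shift from the ketal carbon to give a dioxolanylium ion, and the seven-membered closure itself is entropically less favoured than the known five- and six-membered cases. The fallback uses known chemistry and sets out from 20: iodoetherification with N-iodosuccinimide in CH2Cl2 at 0 °C (7-exo attack of the hydroxyl on the iodonium ion at the more substituted carbon) should give the 2-(iodomethyl)oxepane F1 as a mixture at the new quaternary carbon. Radical deiodination with Bu3SnH and azobisisobutyronitrile in toluene at 80 °C then turns CH2I into the second methyl group, which removes that stereocentre, and the route is rejoined at 21.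

Step 21. The reductive C–S cleavage of a primary alkyl thioether may be incomplete, the hindered alkyllithium may be protonated before transmetalation, or the mixed cuprate may transfer its alkyl group too slowly. The fallback sets out from 27 and 22 and uses a sulfone-stabilised carbanion in place of the organocopper. Oxidation of 27 with H2O2 and catalytic (NH4)6Mo7O24 in ethanol should give the phenyl sulfone F2. n-BuLi in THF/hexamethylphosphoric triamide at −78 °C gives the lithiated sulfone F3, which adds in Michael fashion to 22 to give, after protonation from the face opposite the axial methyl group, the keto sulfone F4. MeMgBr/CeCl3 converts F4 into the hydroxy sulfone F5, and reductive desulfonylation with sodium amalgam Na(Hg) and Na2HPO4 in MeOH at −20 °C rejoins the route at 32.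

Step 23. The ketal is deactivated by the adjacent ether carbon, and the acid strength needed to open it may protonate the exocyclic alkene (migration into ring A) or ionise the tertiary carbinol. The fallback sets out from 22 and 27 and frees the ring D ketone before either sensitive group exists. Treating 22 with p-toluenesulfonic acid in acetone/H2O (its only alkene is the acid-stable conjugated one) gives the ene-dione F6. Conjugate addition of cuprate 29 (generated from 27 as in step 21, with Me3SiCl) is selective for the enone and gives the silyl enol ether F7, which K2CO3 in MeOH converts into the diketone F8. MeTi(OiPr)3 in THF at −20 °C → rt, a reagent with strong steric discrimination between ketones, should add equatorially to the cyclohexanone and leave the oxepanone flanked by the fully substituted C2 untouched, giving the silyl ether F9. HF·pyridine in THF/pyridine removes the triethylsilyl group under conditions mild to the alkene and arrives at 33.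

**Further compounds**

F1 | step 14 | [(5aS,9aS)-2-(iodomethyl)-2,5a-dimethyl-3,7-dioxoperhydro-1-benzoxepin-6-yl]methyl pivalate 3-ethylene ketal (C2 and C6 epimers) | O=C1CC[C@@H]2OC(C)(CI)C3(OCCO3)CC[C@@]2(C)C1COC(=O)C(C)(C)C
F2 | step 21 | (3S,5aS,6R,9aS)-2,2,5a-trimethyl-7-methylidene-6-[(phenylsulfonyl)methyl]-3-(triethylsilyloxy)perhydro-1-benzoxepine | C=C1CC[C@@H]2OC(C)(C)[C@@H](O[Si](CC)(CC)CC)CC[C@@]2(C)[C@@H]1CS(=O)(=O)c1ccccc1
F3 | step 21 | α-lithio derivative of sulfone F2 | C=C1CC[C@@H]2OC(C)(C)[C@@H](O[Si](CC)(CC)CC)CC[C@@]2(C)[C@@H]1C([Li])S(=O)(=O)c1ccccc1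
F4 | step 21 | linked ketone 31 bearing a phenylsulfonyl group on the linker carbon next to ring A (epimers at that carbon) | C=C1CC[C@@H]2OC(C)(C)[C@@H](O[Si](CC)(CC)CC)CC[C@@]2(C)[C@@H]1C(S(=O)(=O)c1ccccc1)C[C@H]1[C@]2(C)CCC3(OCCO3)C(C)(C)O[C@H]2CCC1=O
F5 | step 21 | linked tertiary alcohol 32 bearing a phenylsulfonyl group on the linker carbon next to ring A (epimers at that carbon) | C=C1CC[C@@H]2OC(C)(C)[C@@H](O[Si](CC)(CC)CC)CC[C@@]2(C)[C@@H]1C(S(=O)(=O)c1ccccc1)C[C@H]1[C@]2(C)CCC3(OCCO3)C(C)(C)O[C@H]2CC[C@@]1(C)O
F6 | step 23 | (5aS,9aS)-2,2,5a-trimethyl-6-methylideneperhydro-1-benzoxepine-3,7-dione | C=C1C(=O)CC[C@@H]2OC(C)(C)C(=O)CC[C@@]12C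
F7 | step 23 | trimethylsilyl enol ether of the linked diketone (ring D ketone free) | C=C1CC[C@@H]2OC(C)(C)[C@@H](O[Si](CC)(CC)CC)CC[C@@]2(C)[C@@H]1CCC1=C(O[Si](C)(C)C)CC[C@@H]2OC(C)(C)C(=O)CC[C@@]12C
F8 | step 23 | linked diketone: ring A/B silyl ether joined to the ring C/D 3,7-dione | C=C1CC[C@@H]2OC(C)(C)[C@@H](O[Si](CC)(CC)CC)CC[C@@]2(C)[C@@H]1CC[C@H]1[C@]2(C)CCC(=O)C(C)(C)O[C@H]2CCC1=O
F9 | step 23 | ring B triethylsilyl ether of the target | C=C1CC[C@@H]2OC(C)(C)[C@@H](O[Si](CC)(CC)CC)CC[C@@]2(C)[C@@H]1CC[C@H]1[C@]2(C)CCC(=O)C(C)(C)O[C@H]2CC[C@@]1(C)O
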